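Ring B is closed last through the C5–C6 bond. An allylsamarium at C6, formed from an E/Z mixture of allylic bromides, adds to the C5 ketone of ring A in a stereoconvergent intramolecular Barbier reaction. The step exploits that C5 lies between the fully substituted C4 and C10: the ketone cannot enolise, and its carbinol later loses water only toward C6, giving the 5,7-diene of ring B, whose hydrogenation anti to the C10 methyl sets C5–H trans. The precursor is an actinol-derived cyclohexanone; its C10 and C9 stereocentres come from a Claisen rearrangement directed by the C2 silyloxy group.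

Key step: step 10

Remark: atoms carry labdane numbers (ring A = C1–C5 and C10; ring B = C5–C10; C17 on C8; C20 on C10; side chain C11–C16), and (4R,6R)-actinol and geraniol are assumed to be purchasable.

Step 1
Reactants: 1 geraniol
Product: 2 geranyl tert-butyldiphenylsilyl ether
Conditions: t-BuPh2SiCl, imidazole, DMF, 0 °C to rt
Reagents that add atoms: tert-butyl(chloro)diphenylsilane, CC(C)(C)[Si](Cl)(c1ccccc1)c1ccccc1
Why: Silylation of the primary allylic alcohol should give an ether that tolerates the later organometallic, acidic and reductive steps; no stereocentre is formed.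

Step 2
Reactants: 2 geranyl tert-butyldiphenylsilyl ether
Product: 4 (E)-6-(tert-butyldiphenylsilyloxy)-4-methylhex-4-enal, via ozonide 3 (not isolated)
Conditions: O3 (1.0 equiv, Sudan Red 7B end point), CH2Cl2, −78 °C; then Me2S, −78 °C to rt
Reagents that add atoms: ozone, [O-][O+]=O
Why: Chemoselective ozonolysis with reductive work-up should cleave only the electron-richer 6,7-alkene of the geranyl chain, because the 2,3-alkene is deactivated by the allylic oxygen, so the E alkene is kept.

Step 3
Reactants: 4 (E)-6-(tert-butyldiphenylsilyloxy)-4-methylhex-4-enal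
Product: 5 (E)-tert-butyl[(3-methylhept-2-en-6-yn-1-yl)oxy]diphenylsilane
Conditions: dimethyl (1-diazo-2-oxopropyl)phosphonate, K2CO3, MeOH, 0 °C to rt
Reagents that add atoms: Ohira–Bestmann reagent, CC(=O)C(=[N+]=[N-])P(=O)(OC)OC
Why: Seyferth–Gilbert homologation in its Ohira–Bestmann form should convert the enolisable aldehyde into the terminal alkyne under mild base that does not move the trisubstituted alkene.

Step 4
Reactants: 5 (E)-tert-butyl[(3-methylhept-2-en-6-yn-1-yl)oxy]diphenylsilane
Product: 7 (E)-8-(tert-butyldiphenylsilyloxy)-6-methyloct-6-en-2-yn-1-ol, via lithium acetylide 6 (not isolated)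
Conditions: n-BuLi, THF, −78 °C; (CH2O)n, −78 °C to rt; H2O
Reagents that add atoms: formaldehyde (as paraformaldehyde), C=O
Why: Acetylide hydroxymethylation (deprotonation of the terminal alkyne and addition to formaldehyde) should give the propargylic alcohol that directs the next step.

Step 5
Reactants: 7 (E)-8-(tert-butyldiphenylsilyloxy)-6-methyloct-6-en-2-yn-1-ol
Product: 9 (2E,6E)-8-(tert-butyldiphenylsilyloxy)-2-ethenyl-6-methylocta-2,6-dien-1-ol, via oxamagnesacycle 8 (not isolated)
Conditions: CH2=CHMgCl (3 equiv), THF–toluene, 80 °C; then aq. NH4Cl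
Reagents that add atoms: vinylmagnesium chloride, C=C[Mg]Cl
Why: Alkoxide-directed anti-carbomagnesiation of the propargylic alcohol puts vinyl on the proximal alkyne carbon and magnesium on the distal one in a five-membered chelate, so protonolysis should give the 2-vinyl allylic alcohol with the chain cis to vinyl and trans to CH2OH (E), the geometry that later sets C9.

Step 6
Reactants: 9 (2E,6E)-8-(tert-butyldiphenylsilyloxy)-2-ethenyl-6-methylocta-2,6-dien-1-ol
Product: 10 (2E,6E)-8-(tert-butyldiphenylsilyloxy)-2-ethenyl-6-methylocta-2,6-dien-1-yl methanesulfonate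
Conditions: MsCl, Et3N, CH2Cl2, −30 °C; used crude
Reagents that add atoms: methanesulfonyl chloride, CS(=O)(=O)Cl
Why: Sulfonylation of the primary allylic alcohol should give a hard electrophile suited to O-alkylation of an enolate; no stereocentre is touched.

Step 7
Reactants: 11 (4R,6R)-actinol, i.e. (4R,6R)-4-hydroxy-2,2,6-trimethylcyclohexanone
Product: 12 (4R,6R)-4-(tert-butyldimethylsilyloxy)-2,2,6-trimethylcyclohexanone
Conditions: t-BuMe2SiCl, imidazole, DMF, rt
Reagents that add atoms: tert-butyl(chloro)dimethylsilane, CC(C)(C)[Si](C)(C)Cl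
Why: Silylation of the secondary alcohol keeps the future C2 stereocentre and installs the bulky group that directs the Claisen rearrangement.

Step 8
Reactants: 12 (4R,6R)-4-(tert-butyldimethylsilyloxy)-2,2,6-trimethylcyclohexanone; 10 (2E,6E)-8-(tert-butyldiphenylsilyloxy)-2-ethenyl-6-methylocta-2,6-dien-1-yl methanesulfonate
Product: 15 dienyl ketone (C5 ketone of ring A; C10 carries methyl cis to the C2 silyloxy group and C9; C9 carries buta-1,3-dien-2-yl and the C11–C16 chain), via potassium enolate 13 (not isolated), via allyl enol ether 14 (not isolated)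
Conditions: KN(SiMe3)2, THF, −78 °C; DMPU, then 10, −78 to 0 °C; then toluene, 110 °C
Reagents that add atoms: none
Why: Enolate O-alkylation followed by Claisen rearrangement: the tetrasubstituted potassium enolate should react at oxygen with the allylic sulfonate in DMPU, and the [3,3] shift through a chair transition state forms C10–C9 on the face anti to the C2 silyloxy group (sets C10, methyl cis to OSi) with C11 equatorial as dictated by the E allyl geometry (sets C9).

Step 9
Reactants: 15 dienyl ketone
Product: 16 allylic bromide (Br on C6, C7=C8 with C17 methyl; E/Z mixture)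
Conditions: HBr (1.05 equiv, 33% in AcOH), CH2Cl2, −78 to −40 °C
Reagents that add atoms: hydrogen bromide, Br
Why: Electrophilic hydrobromination of the 2-substituted 1,3-diene: protonation at C17 gives the tertiary allyl cation and bromide capture at C6 should give the primary allylic bromide (1,4-addition, as isoprene gives prenyl bromide), while the isolated trisubstituted alkene reacts more slowly at low temperature; no stereocentre is formed and the E/Z ratio does not matter.

Step 10
Reactants: 16 allylic bromide
Product: 18 bicyclic tertiary alcohol (5-hydroxy-labda-7,13-diene bis-silyl ether), via allylsamarium diiodide 17 (not isolated)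
Conditions: SmI2 (2.5 equiv), THF, 0 °C, slow addition of 16 at high dilution; then aq. NH4Cl
Reagents that add atoms: none
Why: SmI2 reduces the allylic C–Br bond by two single-electron transfers to an allylsamarium in which metal migration between C6 and C8 interconverts the E and Z forms (and any tertiary bromide regioisomer), and the Z form adds through C6 to the C5 carbonyl. The closest known reaction type is the intramolecular samarium Barbier reaction of allylic halides with ketones. Ring B closes as a six-membered ring through the C6–C5 bond (6-exo addition to the carbonyl), whereas closure through C8 would give a strained four-membered ring and is not expected. The new C5 carbinol centre is not controlled and need not be, since step 11 erases it, and C9 and C10 are untouched. The step needs reduction of the bromide before the hindered dialkyl ketone and addition without enolisation, both secured by the ketone lying between the quaternary C4 and C10, and high dilution should suppress Wurtz coupling.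

Step 11
Reactants: 18 bicyclic tertiary alcohol
Product: 19 labda-5,7,13-triene bis-silyl ether (homoannular 5,7-diene in ring B)
Conditions: SOCl2, pyridine, 0 °C
Reagents that add atoms: none
Why: Dehydration of the tertiary alcohol through its chlorosulfite (E2 with pyridine): only C6 carries β-hydrogens because C4 and C10 are quaternary, so the 5,7-diene should be the only alkene isomer, and both C5 epimers of 18 converge.

Step 12
Reactants: 19 labda-5,7,13-triene bis-silyl ether
Product: 20 (2S,5R,9R,10R)-2-(tert-butyldimethylsilyloxy)-15-(tert-butyldiphenylsilyloxy)labda-7,13(E)-diene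
Conditions: H2 (1 atm), Raney Ni (W-2), EtOAc, rt
Reagents that add atoms: none
Why: Chemoselective catalytic hydrogenation of a homoannular 5,7-diene: as with 7-dehydrosterols, hydrogen should add 1,2 to the 5,6-double bond from the face opposite the C10 methyl and the axial C4 methyl, which sets C5–H trans to C20 and leaves the trisubstituted 7,8- and 13,14-alkenes.

Step 13
Reactants: 20 bis-silyl ether
Product: 21 (2S,5R,9R,10R)-labda-7,13(E)-diene-2,15-diol
Conditions: Bu4NF, THF, 50 °C
Reagents that add atoms: none
Why: Fluoride-mediated desilylation should remove both silyl ethers without touching the alkenes or any stereocentre.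

Step 14
Reactants: 21 (2S,5R,9R,10R)-labda-7,13(E)-diene-2,15-diol
Product: 22 (2S,5R,9R,10R)-labda-7,13(E)-diene-2,15-diyl diacetate (CNP0314870.1)
Conditions: Ac2O, pyridine, DMAP, CH2Cl2, rt
Reagents that add atoms: acetic anhydride, CC(=O)OC(C)=O
Why: DMAP-catalysed acylation should esterify both the primary allylic and the hindered axial secondary alcohol with retention, giving the target.

Compound list
1 | geraniol | CC(C)=CCC/C(C)=C/CO | starting material
2 | geranyl tert-butyldiphenylsilyl ether | CC(C)=CCC/C(C)=C/CO[Si](c1ccccc1)(c1ccccc1)C(C)(C)C | intermediate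
3 | ozonide of 2 at the 6,7-alkene (not isolated) | CC1(C)OOC(CC/C(C)=C/CO[Si](c2ccccc2)(c2ccccc2)C(C)(C)C)O1 | intermediate
4 | (E)-6-(tert-butyldiphenylsilyloxy)-4-methylhex-4-enal | O=CCC/C(C)=C/CO[Si](c1ccccc1)(c1ccccc1)C(C)(C)C | intermediate
5 | (E)-tert-butyl[(3-methylhept-2-en-6-yn-1-yl)oxy]diphenylsilane | C#CCC/C(C)=C/CO[Si](c1ccccc1)(c1ccccc1)C(C)(C)C | intermediate
6 | lithium acetylide of 5 (not isolated) | [Li]C#CCC/C(C)=C/CO[Si](c1ccccc1)(c1ccccc1)C(C)(C)C | intermediate
7 | (E)-8-(tert-butyldiphenylsilyloxy)-6-methyloct-6-en-2-yn-1-ol | OCC#CCC/C(C)=C/CO[Si](c1ccccc1)(c1ccccc1)C(C)(C)C | intermediate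
8 | oxamagnesacycle from anti-vinylmagnesiation of 7 (not isolated) | C=CC1=C(CC/C(C)=C/CO[Si](c2ccccc2)(c2ccccc2)C(C)(C)C)[Mg]OC1 | intermediate
9 | (2E,6E)-8-(tert-butyldiphenylsilyloxy)-2-ethenyl-6-methylocta-2,6-dien-1-ol | OC/C(C=C)=C/CC/C(C)=C/CO[Si](c1ccccc1)(c1ccccc1)C(C)(C)C | intermediate
10 | methanesulfonate of 9 | CS(=O)(=O)OC/C(C=C)=C/CC/C(C)=C/CO[Si](c1ccccc1)(c1ccccc1)C(C)(C)C | intermediate
11 | (4R,6R)-actinol, (4R,6R)-4-hydroxy-2,2,6-trimethylcyclohexanone | O=C1C(C)(C)C[C@H](O)C[C@H]1C | starting material
12 | (4R,6R)-4-(tert-butyldimethylsilyloxy)-2,2,6-trimethylcyclohexanone | O=C1C(C)(C)C[C@H](O[Si](C)(C)C(C)(C)C)C[C@H]1C | intermediate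
13 | potassium enolate of 12 (not isolated) | CC1=C([O-])C(C)(C)C[C@H](O[Si](C)(C)C(C)(C)C)C1.[K+] | intermediate
14 | allyl enol ether from O-alkylation of 13 by 10 (not isolated) | CC1=C(OC/C(C=C)=C/CC/C(C)=C/CO[Si](c2ccccc2)(c2ccccc2)C(C)(C)C)C(C)(C)C[C@H](O[Si](C)(C)C(C)(C)C)C1 | intermediate
15 | dienyl ketone: ring A C5 ketone, C10 methyl cis to C2–OSi, C9 bearing buta-1,3-dien-2-yl and the C11–C16 chain; C2, C9, C10 as in 22 | C=CC(=C)[C@@H](CC/C(C)=C/CO[Si](c1ccccc1)(c1ccccc1)C(C)(C)C)[C@]1(C)C[C@@H](O[Si](C)(C)C(C)(C)C)CC(C)(C)C1=O | intermediate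
16 | allylic bromide: Br–C6H2–C7H=C8(CH3)–C9, E/Z mixture (alkene geometry left open in the SMILES) | BrCC=C(C)[C@@H](CC/C(C)=C/CO[Si](c1ccccc1)(c1ccccc1)C(C)(C)C)[C@]1(C)C[C@@H](O[Si](C)(C)C(C)(C)C)CC(C)(C)C1=O | intermediate
17 | allylsamarium diiodide from 16 (not isolated; fluxional between C6 and C8) | I[Sm](I)CC=C(C)[C@@H](CC/C(C)=C/CO[Si](c1ccccc1)(c1ccccc1)C(C)(C)C)[C@]1(C)C[C@@H](O[Si](C)(C)C(C)(C)C)CC(C)(C)C1=O | intermediate
18 | 2-(tert-butyldimethylsilyloxy)-15-(tert-butyldiphenylsilyloxy)labda-7,13(E)-dien-5-ol; C2, C9, C10 as in 22, C5 carbinol configuration left open | CC(C)(C)[Si](c1ccccc1)(c1ccccc1)OC/C=C(\C)CC[C@@H]1C(C)=CCC2(O)C(C)(C)C[C@H](O[Si](C)(C)C(C)(C)C)C[C@@]12C | intermediate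
19 | 2-(tert-butyldimethylsilyloxy)-15-(tert-butyldiphenylsilyloxy)labda-5,7,13(E)-triene; C2, C9, C10 as in 22 | CC(C)(C)[Si](c1ccccc1)(c1ccccc1)OC/C=C(\C)CC[C@@H]1C(C)=CC=C2C(C)(C)C[C@H](O[Si](C)(C)C(C)(C)C)C[C@@]12C | intermediate
20 | (2S,5R,9R,10R)-2-(tert-butyldimethylsilyloxy)-15-(tert-butyldiphenylsilyloxy)labda-7,13(E)-diene | CC(C)(C)[Si](c1ccccc1)(c1ccccc1)OC/C=C(\C)CC[C@@H]1C(C)=CC[C@@H]2C(C)(C)C[C@H](O[Si](C)(C)C(C)(C)C)C[C@@]12C | intermediate
21 | (2S,5R,9R,10R)-labda-7,13(E)-diene-2,15-diol | OC/C=C(\C)CC[C@@H]1C(C)=CC[C@@H]2C(C)(C)C[C@H](O)C[C@@]12C | intermediate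
22 | (2S,5R,9R,10R)-labda-7,13(E)-diene-2,15-diyl diacetate | CC(=O)OC/C=C(\C)CC[C@@H]1C(C)=CC[C@@H]2C(C)(C)C[C@H](OC(C)=O)C[C@@]12C | target

Total steps: 14. Longest linear sequence: 13 steps (steps 1–6, then 8–14).

Steps most likely to fail

Step 8. The enolate may alkylate at C10 instead of oxygen, which would give the linear allylated ketone, or the [3,3] shift may lose facial or chair control. The fallback forms the C5–O bond by cross-coupling instead of enolate alkylation. It sets out from 12, which is condensed with N2H4·H2O (Et3N, EtOH, reflux) to the hydrazone F1. F1 is converted by the Barton vinyl iodide reaction (I2, tetramethylguanidine, Et2O) into the ring A vinyl iodide F2. F2 is coupled with dienol 9 (CuI, 3,4,7,8-tetramethyl-1,10-phenanthroline, Cs2CO3, toluene, 120 °C), which gives the allyl enol ether 14 and lets it rearrange in the same pot. The fallback rejoins the route at 15 and makes step 6 unnecessary.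

Step 10. The allylsamarium may be protonated or may dimerise before it adds to the very hindered carbonyl. The fallback changes the bond-forming mode to a ketyl–olefin reductive cyclisation and sets out from 15, skipping step 9. With SmI2, HMPA and t-BuOH in THF, the C5 ketyl radical should add to the diene terminus C6, and the resulting allyl radical is reduced and protonated. This makes no new compound (F0) and rejoins the route at 18. Any 8(17)-alkene isomer would have to be separated.

Step 12. Hydrogen may also reduce the 7,8- or 13,14-alkene, or may be delivered to the wrong face. The fallback sets C5 by radical deoxygenation instead and sets out from 18. Acylation with methyl chlorooxoacetate (DMAP, pyridine) gives the tertiary methyl oxalate F3. Treatment of F3 with Bu3SnH and AIBN (toluene, 110 °C) generates the C5 radical, which should take hydrogen on the face opposite the C10 and axial C4 methyls. The fallback rejoins the route at 20 and skips step 11.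

Further compounds
F1 | step 8 | hydrazone of 12 | NN=C1C(C)(C)C[C@H](O[Si](C)(C)C(C)(C)C)C[C@H]1C
F2 | step 8 | (R)-4-(tert-butyldimethylsilyloxy)-1-iodo-2,6,6-trimethylcyclohexene | CC1=C(I)C(C)(C)C[C@H](O[Si](C)(C)C(C)(C)C)C1
F0 | step 10 | none | none
F3 | step 12 | methyl oxalate of 18 at C5–O | CC(C)(C)[Si](c1ccccc1)(c1ccccc1)OC/C=C(\C)CC[C@@H]1C(C)=CCC2(OC(=O)C(=O)OC)C(C)(C)C[C@H](O[Si](C)(C)C(C)(C)C)C[C@@]12C
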